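## Retrosynthetic overview

1. The target is (5R,6R,7S,10R)-eudesm-3-en-6β-yl (E)-4-hydroxycinnamate. The ester is made last from the 6β-alcohol 23 (malonate half-ester, then Knoevenagel–Doebner), and 23 comes from the C6 ketone 22 by equatorial hydride delivery.
2. Ring B is closed last at C7–C8. Me2CuLi adds to the crotonyl ketone C6(=O)–C7=C11 of the monocyclic iodide 18, and the resulting C6=C7 enolate alkylates the C8 iodide. The enabling feature is the C6 carbonyl: C7 sits on one side (isopropyl = propenyl carbon C11 + cuprate methyl), and on the other side the path C5–C10–C9–C8 places the primary C8 six atoms from C7.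
3. Iodide 18 comes from a temporary ring that is absent from the target: the δ-lactone 13, in which an oxygen takes the place of C7 (C6(=O)–O–C8). Propenyllithium opens it and the freed C8–OH becomes the iodide.
4. The lactone controls C5. Carbonylative lactonisation of the hydroxy vinyl triflate 9 gives the conjugated lactone 11; its dienolate is protonated anti to the angular methyl to give the trans-fused 3,4-ene lactone 13.
5. C10 is set by Pd-catalysed decarboxylative asymmetric allylation (1 → 5), and the allyl group is cut by ozonolysis to the C9–C8 arm. Ring order: A (bought), temporary lactone (step 5), B (step 9).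

Key step: step 9

Remark on the chemistry (assumptions): eudesmane numbering is used throughout (C1–C10 ring carbons, C11 the isopropyl CH, C14 the angular methyl, C15 the alkene methyl). Ketone 1 is used as the commercial cis/trans mixture; its second methyl-bearing CH is a spectator stereocentre that is carried as an epimer mixture in 5 and erased in step 3. Catalyst control in step 2 is assumed to override it.

## Route

Step 1
Reactants: 1 2,6-dimethylcyclohexan-1-one (cis/trans mixture); 2 allyl chloroformate
Product: 4 2,6-dimethylcyclohex-1-en-1-yl prop-2-en-1-yl carbonate (racemic), via lithium enolate 3 (not isolated)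
Conditions: LDA, TMEDA, THF, −78 → 0 °C; then 2, −78 °C → rt
Reagents that add atoms: allyl chloroformate (2), C=CCOC(=O)Cl
Why: The hindered, fully substituted lithium enolate should be acylated on oxygen by the chloroformate (enol carbonate formation); no stereocentre of the target is involved.

Step 2
Reactants: 4
Product: 5 (2R)-2,6-dimethyl-2-(prop-2-en-1-yl)cyclohexan-1-one (mixture of C6 epimers)
Conditions: Pd2(dba)3 (2.5 mol %), (R)-t-BuPHOX (6 mol %), THF, 25 °C
Reagents that add atoms: none
Why: Pd-catalysed decarboxylative asymmetric allylic alkylation (Tsuji allylation) through a Pd enolate/π-allyl pair; the (R)-PHOX ligand should set the quaternary carbon (future C10) as R, the (S)-ligand being known to give (S)-2-allyl-2-methylcyclohexanone in this series.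

Step 3
Reactants: 5
Product: 7 (6R)-2,6-dimethyl-6-(prop-2-en-1-yl)cyclohex-1-en-1-yl trifluoromethanesulfonate, via potassium enolate 6 (not isolated)
Conditions: KHMDS, THF, −78 → 0 °C; PhNTf2, −78 °C → rt
Reagents that add atoms: N-phenylbis(trifluoromethanesulfonimide), O=S(=O)(N(c1ccccc1)S(=O)(=O)C(F)(F)F)C(F)(F)F
Why: The ketone can enolise only toward the methyl-bearing carbon, so O-triflation of the enolate should give a single tetrasubstituted enol triflate and erase the spectator stereocentre.

Step 4
Reactants: 7
Product: 9 (6R)-6-(2-hydroxyethyl)-2,6-dimethylcyclohex-1-en-1-yl trifluoromethanesulfonate, via aldehyde 8 (not isolated)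
Conditions: O3, CH2Cl2–MeOH, −78 °C; then NaBH4, −78 → 0 °C
Reagents that add atoms: ozone, [O-][O+]=O
Why: Ozonolysis with reductive work-up: ozone should cleave the terminal alkene far faster than the electron-poor tetrasubstituted enol triflate, and borohydride reduces the aldehyde, trimming the allyl group to the two-carbon arm C9–C8.

Step 5
Reactants: 9; 10 carbon monoxide
Product: 11 (4aR)-4a,8-dimethyl-3,4,4a,5,6,7-hexahydro-1H-isochromen-1-one
Conditions: Pd(PPh3)4 (5 mol %), CO (1 atm), Et3N, DMF, 70 °C
Reagents that add atoms: carbon monoxide (10), [C-]#[O+]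
Why: Intramolecular alkoxycarbonylation: Pd(0) inserts into the vinyl triflate, CO gives the acyl-palladium, and the tethered hydroxyl traps it to form the six-membered unsaturated lactone, the temporary 7-oxa counterpart of ring B that brings in C6.

Step 6
Reactants: 11
Product: 13 (4aR,8aR)-4a,8-dimethyl-3,4,4a,5,6,8a-hexahydro-1H-isochromen-1-one, via potassium dienolate 12 (not isolated)
Conditions: KOt-Bu, t-BuOH–THF, 0 °C → rt; then poured into cold aq. AcOH
Reagents that add atoms: none
Why: Deconjugative protonation of an extended enolate: reversible γ-deprotonation should favour the endocyclic C3=C4 dienolate, and kinetic α-protonation at C5 should occur anti to the axial angular methyl on the adjacent C10 of the rigid bicycle, setting the trans ring fusion (5R) and the 3,4-alkene.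

Step 7
Reactants: 13; 14 (E)-1-bromoprop-1-ene
Product: 17 (2E)-1-[(1R,6R)-6-(2-hydroxyethyl)-2,6-dimethylcyclohex-2-en-1-yl]but-2-en-1-one, via (E)-prop-1-enyllithium 15 (not isolated), via lithium lactolate 16 (not isolated)
Conditions: 14, t-BuLi (2 equiv), Et2O, −78 °C; then 13, THF, −78 °C; aq. NH4Cl
Reagents that add atoms: (E)-prop-1-enyllithium (15), C/C=C/[Li], made in the flask from (E)-1-bromoprop-1-ene (14), C/C=C/Br
Why: Mono-addition of an alkenyllithium to a lactone at −78 °C should give a tetrahedral lactolate that collapses to the enone only on work-up, so the ring O–C8 bond ends as the free primary alcohol and the C5 stereocentre is kept.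

Step 8
Reactants: 17
Product: 18 (2E)-1-[(1R,6R)-6-(2-iodoethyl)-2,6-dimethylcyclohex-2-en-1-yl]but-2-en-1-one
Conditions: I2, PPh3, imidazole, CH2Cl2, 0 °C → rt
Reagents that add atoms: iodine, II
Why: Appel-type iodination converts the primary alcohol to the iodide by SN2 under nearly neutral conditions that should leave the β,γ-unsaturated enone and C5–H untouched.

Step 9
Reactants: 18; 19 methyllithium
Product: 22 (2S,4aR,8aR)-4a,8-dimethyl-2-(propan-2-yl)-3,4,4a,5,6,8a-hexahydronaphthalen-1(2H)-one [(5R,7S,10R)-eudesm-3-en-6-one], via lithium dimethylcuprate 20 (not isolated), via lithium enolate 21 (not isolated)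
Conditions: MeLi (2.3 equiv), CuI (1.15 equiv), Et2O, −78 °C; 18 added (0.01 M), −78 °C; then DMPU–THF, −78 → 0 °C; AcOH, −78 °C, then aq. NH4Cl
Reagents that add atoms: lithium dimethylcuprate (20), [Li+].C[Cu-]C, made in the flask from methyllithium (19), [Li]C
Why: Tandem conjugate addition–cycloalkylation (Michael-initiated ring closure): Me2CuLi adds to C11 of the s-cis (E)-crotonyl ketone to give the (Z)-enolate 21 regiospecifically at C6=C7, and on adding DMPU and warming this enolate displaces the primary iodide at C8. The closest known reaction type is cuprate addition to an enone followed by intramolecular alkylation of the enolate by an ω-halide. Ring B closes in the 6-(enolendo)-exo-tet mode, the mode in which six-membered rings form by C- rather than O-alkylation. C7 is set in a chair-like transition state fused trans to ring A, in which the group cis to the enolate oxygen (the new isopropyl) becomes equatorial (7S); C5 and C10 are the controlling elements. The step needs the enolate at C7 rather than at the more acidic C5–H, and attack on the enone before the iodide. The first is secured by making the enolate by conjugate addition instead of by base and by high dilution so that cyclisation outruns proton transfer; the second by the much faster 1,4-addition of the cuprate at −78 °C.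

Step 10
Reactants: 22
Product: 23 (1R,2S,4aR,8aR)-4a,8-dimethyl-2-(propan-2-yl)-1,2,3,4,4a,5,6,8a-octahydronaphthalen-1-ol (eudesm-3-en-6β-ol)
Conditions: L-Selectride, THF, −78 °C; then NaOH, H2O2, 0 °C
Reagents that add atoms: none
Why: Hydride reduction of a hindered cyclohexanone: the bulky hydride should attack C6 along the equatorial trajectory from the α-face because the axial approach is blocked by the syn-axial C10 methyl, giving the axial 6β-alcohol (6R) without base that could move the alkene into conjugation.

Step 11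
Reactants: 23; 24 Meldrum's acid (2,2-dimethyl-1,3-dioxane-4,6-dione)
Product: 25 3-{[(1R,2S,4aR,8aR)-4a,8-dimethyl-2-(propan-2-yl)-1,2,3,4,4a,5,6,8a-octahydronaphthalen-1-yl]oxy}-3-oxopropanoic acid
Conditions: 24, toluene, 100 °C
Reagents that add atoms: Meldrum's acid (24), CC1(C)OC(=O)CC(=O)O1
Why: Thermal alcoholysis of Meldrum's acid (loss of acetone) is a small, reactive acyl transfer that should acylate even the hindered axial alcohol, giving the hydrogen malonate with retention at C6.

Step 12
Reactants: 25; 26 4-hydroxybenzaldehyde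
Product: 28 (1R,2S,4aR,8aR)-4a,8-dimethyl-2-(propan-2-yl)-1,2,3,4,4a,5,6,8a-octahydronaphthalen-1-yl (2E)-3-(4-hydroxyphenyl)prop-2-enoate, via arylidenemalonate half-ester 27 (not isolated)
Conditions: 26, pyridine, piperidine (cat.), 70 °C
Reagents that add atoms: 4-hydroxybenzaldehyde (26), O=Cc1ccc(O)cc1
Why: Knoevenagel–Doebner condensation of the malonate half-ester with the aldehyde followed by decarboxylation should give the (E)-cinnamate directly, so the phenol needs no protecting group.

## Compound list

1 | 2,6-dimethylcyclohexan-1-one (cis/trans mixture) | CC1CCCC(C)C1=O | starting material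
2 | allyl chloroformate | C=CCOC(=O)Cl | starting material
3 | lithium 2,6-dimethylcyclohex-1-en-1-olate | CC1CCCC(C)=C1[O-].[Li+] | intermediate
4 | 2,6-dimethylcyclohex-1-en-1-yl prop-2-en-1-yl carbonate (racemic) | C=CCOC(=O)OC1=C(C)CCCC1C | intermediate
5 | (2R)-2,6-dimethyl-2-(prop-2-en-1-yl)cyclohexan-1-one (C6 epimers) | CC1CCC[C@](C)(CC=C)C1=O | intermediate
6 | potassium (6R)-2,6-dimethyl-6-(prop-2-en-1-yl)cyclohex-1-en-1-olate | CC1CCC[C@](C)(CC=C)C=1[O-].[K+] | intermediate
7 | (6R)-2,6-dimethyl-6-(prop-2-en-1-yl)cyclohex-1-en-1-yl trifluoromethanesulfonate | CC1CCC[C@](C)(CC=C)C=1OS(=O)(=O)C(F)(F)F | intermediate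
8 | (6R)-2,6-dimethyl-6-(2-oxoethyl)cyclohex-1-en-1-yl trifluoromethanesulfonate | CC1CCC[C@](C)(CC=O)C=1OS(=O)(=O)C(F)(F)F | intermediate
9 | (6R)-6-(2-hydroxyethyl)-2,6-dimethylcyclohex-1-en-1-yl trifluoromethanesulfonate | CC1CCC[C@](C)(CCO)C=1OS(=O)(=O)C(F)(F)F | intermediate
10 | carbon monoxide | [C-]#[O+] | starting material
11 | (4aR)-4a,8-dimethyl-3,4,4a,5,6,7-hexahydro-1H-isochromen-1-one | CC1CCC[C@](C)(CCOC2=O)C=12 | intermediate
12 | potassium dienolate of 11 (C3=C4, C5=C6) | CC1=CCC[C@]2(C)CCOC([O-])=C12.[K+] | intermediate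
13 | (4aR,8aR)-4a,8-dimethyl-3,4,4a,5,6,8a-hexahydro-1H-isochromen-1-one | CC1=CCC[C@]2(C)CCOC(=O)[C@@H]12 | intermediate
14 | (E)-1-bromoprop-1-ene | C/C=C/Br | starting material
15 | (E)-prop-1-enyllithium | C/C=C/[Li] | intermediate
16 | lithium lactolate from 13 and 15 (C6 epimers) | CC1=CCC[C@]2(C)CCOC([O-])(/C=C/C)[C@@H]12.[Li+] | intermediate
17 | (2E)-1-[(1R,6R)-6-(2-hydroxyethyl)-2,6-dimethylcyclohex-2-en-1-yl]but-2-en-1-one | CC1=CCC[C@](C)(CCO)[C@H]1C(=O)/C=C/C | intermediate
18 | (2E)-1-[(1R,6R)-6-(2-iodoethyl)-2,6-dimethylcyclohex-2-en-1-yl]but-2-en-1-one | CC1=CCC[C@](C)(CCI)[C@H]1C(=O)/C=C/C | intermediate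
19 | methyllithium | [Li]C | starting material
20 | lithium dimethylcuprate | [Li+].C[Cu-]C | intermediate
21 | lithium (Z)-enolate from 18 (C6=C7, isopropyl cis to O) | CC1=CCC[C@](C)(CCI)[C@H]1/C([O-])=C/C(C)C.[Li+] | intermediate
22 | (2S,4aR,8aR)-4a,8-dimethyl-2-(propan-2-yl)-3,4,4a,5,6,8a-hexahydronaphthalen-1(2H)-one | CC1=CCC[C@]2(C)CC[C@@H](C(C)C)C(=O)[C@@H]12 | intermediate
23 | (1R,2S,4aR,8aR)-4a,8-dimethyl-2-(propan-2-yl)-1,2,3,4,4a,5,6,8a-octahydronaphthalen-1-ol | CC1=CCC[C@]2(C)CC[C@@H](C(C)C)[C@@H](O)[C@@H]12 | intermediate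
24 | Meldrum's acid | CC1(C)OC(=O)CC(=O)O1 | starting material
25 | hydrogen malonate of 23 | CC1=CCC[C@]2(C)CC[C@@H](C(C)C)[C@@H](OC(=O)CC(=O)O)[C@@H]12 | intermediate
26 | 4-hydroxybenzaldehyde | O=Cc1ccc(O)cc1 | starting material
27 | (4-hydroxybenzylidene)malonate half-ester of 23 | CC1=CCC[C@]2(C)CC[C@@H](C(C)C)[C@@H](OC(=O)C(=Cc3ccc(O)cc3)C(=O)O)[C@@H]12 | intermediate
28 | (1R,2S,4aR,8aR)-4a,8-dimethyl-2-(propan-2-yl)-1,2,3,4,4a,5,6,8a-octahydronaphthalen-1-yl (2E)-3-(4-hydroxyphenyl)prop-2-enoate | CC1=CCC[C@]2(C)CC[C@@H](C(C)C)[C@@H](OC(=O)/C=C/c3ccc(O)cc3)[C@@H]12 | target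

## Step count and risks

Total step count: 12. Longest linear sequence: 12 steps (fully linear from 1).

The three steps most likely to fail, each with one fallback:

Risk 1, step 9 (key step): the doubly activated C5–H of the product or of unreacted ketone may transfer a proton to the enolate before ring closure, which would lose the regiodefined enolate and move the alkene into conjugation. O-alkylation and incomplete facial control at C7 are further risks. The fallback for step 9 sets out from lactone 13 and comes back at ketone 22. Lactone 13 would be opened with two equivalents of lithiated isobutyl phenyl sulfone (n-BuLi, THF, −78 °C) to give 1-[(1R,6R)-6-(2-hydroxyethyl)-2,6-dimethylcyclohex-2-en-1-yl]-3-methyl-2-(phenylsulfonyl)butan-1-one F1. Appel iodination (I2, PPh3, imidazole) would give 1-[(1R,6R)-6-(2-iodoethyl)-2,6-dimethylcyclohex-2-en-1-yl]-3-methyl-2-(phenylsulfonyl)butan-1-one F2. Cs2CO3 in DMF would then close ring B at C7–C8 through the soft β-keto sulfone anion, which is far more acidic than C5–H, giving (4aR,8aR)-4a,8-dimethyl-2-(phenylsulfonyl)-2-(propan-2-yl)-3,4,4a,5,6,8a-hexahydronaphthalen-1(2H)-one F3. SmI2 in THF–MeOH at −78 °C would remove the sulfone, and axial protonation of the samarium enolate at C7 should give 22.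

Risk 2, step 6: deprotonation may occur at the C4 methyl instead of C3, which would give the exocyclic alkene isomer. The dienolate may also be reprotonated at the γ-carbon back to 11, or the C5 protonation may show poor facial selectivity. The fallback for step 6 sets out from lactone 11 and comes back at ketone 22, postponing the deconjugation until after ring closure. Lactone 11 would be opened with (E)-prop-1-enyllithium to (2E)-1-[(6R)-6-(2-hydroxyethyl)-2,6-dimethylcyclohex-1-en-1-yl]but-2-en-1-one F4. Appel iodination would give (2E)-1-[(6R)-6-(2-iodoethyl)-2,6-dimethylcyclohex-1-en-1-yl]but-2-en-1-one F5. Me2CuLi followed by DMPU would give (2S,4aR)-4a,8-dimethyl-2-(propan-2-yl)-3,4,4a,5,6,7-hexahydronaphthalen-1(2H)-one F6, the (7S,10R)-eudesm-4-en-6-one, in which no acidic C5–H exists during the closure. Radical bromination with NBS at the secondary allylic C3 would give (2S,4aS)-7-bromo-4a,8-dimethyl-2-(propan-2-yl)-3,4,4a,5,6,7-hexahydronaphthalen-1(2H)-one F7. Zinc in acetic acid would form the dienolate reductively, and its kinetic protonation at C5 anti to the angular methyl should give 22.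

Risk 3, step 7: the organolithium may enolise the lactone at C5 instead of adding to the carbonyl, or the lactolate may collapse and take up a second equivalent. The fallback for step 7 sets out from lactone 13 and comes back at hydroxy enone 17. DIBAL-H (CH2Cl2, −78 °C) would give (4aR,8aR)-4a,8-dimethyl-3,4,4a,5,6,8a-hexahydro-1H-isochromen-1-ol F8. (E)-Prop-1-enyllithium (2.2 equiv) would add to its open hydroxy-aldehyde form to give (2E)-1-[(1R,6R)-6-(2-hydroxyethyl)-2,6-dimethylcyclohex-2-en-1-yl]but-2-en-1-ol F9. MnO2 (CH2Cl2) would oxidise only the allylic secondary alcohol, giving 17.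

## Further compounds

F1 | step 9 | 1-[(1R,6R)-6-(2-hydroxyethyl)-2,6-dimethylcyclohex-2-en-1-yl]-3-methyl-2-(phenylsulfonyl)butan-1-one (C7 epimers) | CC1=CCC[C@](C)(CCO)[C@H]1C(=O)C(C(C)C)S(=O)(=O)c1ccccc1
F2 | step 9 | 1-[(1R,6R)-6-(2-iodoethyl)-2,6-dimethylcyclohex-2-en-1-yl]-3-methyl-2-(phenylsulfonyl)butan-1-one (C7 epimers) | CC1=CCC[C@](C)(CCI)[C@H]1C(=O)C(C(C)C)S(=O)(=O)c1ccccc1
F3 | step 9 | (4aR,8aR)-4a,8-dimethyl-2-(phenylsulfonyl)-2-(propan-2-yl)-3,4,4a,5,6,8a-hexahydronaphthalen-1(2H)-one (C2 epimers) | CC1=CCC[C@]2(C)CCC(C(C)C)(S(=O)(=O)c3ccccc3)C(=O)[C@@H]12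
F4 | step 6 | (2E)-1-[(6R)-6-(2-hydroxyethyl)-2,6-dimethylcyclohex-1-en-1-yl]but-2-en-1-one | CC1CCC[C@](C)(CCO)C=1C(=O)/C=C/C
F5 | step 6 | (2E)-1-[(6R)-6-(2-iodoethyl)-2,6-dimethylcyclohex-1-en-1-yl]but-2-en-1-one | CC1CCC[C@](C)(CCI)C=1C(=O)/C=C/C
F6 | step 6 | (2S,4aR)-4a,8-dimethyl-2-(propan-2-yl)-3,4,4a,5,6,7-hexahydronaphthalen-1(2H)-one [(7S,10R)-eudesm-4-en-6-one] | CC1CCC[C@]2(C)CC[C@@H](C(C)C)C(=O)C=12
F7 | step 6 | (2S,4aS)-7-bromo-4a,8-dimethyl-2-(propan-2-yl)-3,4,4a,5,6,7-hexahydronaphthalen-1(2H)-one (C7 epimers) | CC1C(Br)CC[C@]2(C)CC[C@@H](C(C)C)C(=O)C=12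
F8 | step 7 | (4aR,8aR)-4a,8-dimethyl-3,4,4a,5,6,8a-hexahydro-1H-isochromen-1-ol (anomers) | CC1=CCC[C@]2(C)CCOC(O)[C@@H]12
F9 | step 7 | (2E)-1-[(1R,6R)-6-(2-hydroxyethyl)-2,6-dimethylcyclohex-2-en-1-yl]but-2-en-1-ol (carbinol epimers) | CC1=CCC[C@](C)(CCO)[C@H]1C(O)/C=C/C
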